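**Retrosynthetic overview**
1. Target 24 comes from a B-alkyl Suzuki–Miyaura coupling (C12–C13) of the 9-vinyl decalin acetate 21 with 4-bromobutenolide 22. Compound 21 comes from α-face reduction and acetylation of the C6 ketone released from silyl trienol ether 18. The vinyl group of 18 is made from the C11 ester by way of CH2OH and CHO.
2. Decalin 15 comes from the acyclic ynone–enoate 13 in one operation that makes C5–C10 and C8=C9 together. Ring A closes first (C5–C10) and ring B second (C8–C9).
3. Enabling feature: ring B (C5–C6–C7–C8–C9–C10) carries its only heteroatom at C6, next to ring-fusion carbon C5 and 1,3 to alkene carbon C8, so polarity alternates round the ring. CH3–C8≡C7–C6(=O)–C5H2 is a donor at C5 and an acceptor at C8. C10(CH3)=C9H–C11O2R* is an acceptor at C10 and a donor at C9. The C1–C4 tether with the gem-dimethyl C4 folds the two units together, and the activating carbon C11 stays in the skeleton.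
4. Compound 13 is assembled from prenal 2 (C4–C6 and two CH3), the Grignard reagent of chloroketal 1 (C1–C3, C10, C20), propynyl Grignard 6 (C7, C8, C17) and chiral phosphonoacetate 11 (C9, C11).
5. Absolute configuration comes from the 8-phenylmenthyl ester, which is lost in the ester reduction that the route needs anyway. C6 then follows from C5 and C10 by substrate control.

Key step: step 6

Numbering: labdane numbering is used throughout. Ring A is C1–C5 plus C10 and ring B is C5–C10. C4 bears the gem-dimethyl group, C10 the angular CH3, and C8 the CH3 C17. The side chain is C11–C12 and the butenolide is C13–C16.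

Assumption: the 8-phenylmenthyl ester in its O-silylated s-trans form is taken to be shielded on one face, as established for Lewis-acid-assisted organocopper additions to (E)-enoates of this alcohol. The enantiomer of the alcohol that furnishes the 5S,10S series is the one used.

**Step 1**
Reactants: 1 2-(3-chloropropyl)-2-methyl-1,3-dioxolane; 2 3-methylbut-2-enal
Product: 5 3,3-dimethyl-6-(2-methyl-1,3-dioxolan-2-yl)hexanal, via Grignard reagent 3 (not isolated), via silyl enol ether 4 (not isolated)
Conditions: Mg, BrCH2CH2Br (cat.), THF, reflux; CuBr·SMe2 (5 mol %), Me3SiCl, DMPU, THF, −78 °C, then 2; K2CO3 (cat.), MeOH, 0 °C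
Reagents that add atoms: magnesium, [Mg] (retained only in 3); chlorotrimethylsilane, C[Si](C)(C)Cl (retained only in 4)
Why: The copper-catalysed, Me3SiCl-accelerated conjugate addition of a Grignard reagent to a β,β-disubstituted enal should build the quaternary C4, and basic methanolysis should cleave only the silyl enol ether and leave the ketal intact.

**Step 2**
Reactants: 5 3,3-dimethyl-6-(2-methyl-1,3-dioxolan-2-yl)hexanal; 6 prop-1-yn-1-ylmagnesium bromide
Product: 8 8-hydroxy-6,6-dimethylundec-9-yn-2-one, via ketal alcohol 7 (not isolated)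
Conditions: THF, −78 → 0 °C; then 1 M HCl, THF, rt
Reagents that add atoms: water, O
Why: Grignard 1,2-addition to the aldehyde followed by acid hydrolysis of the dioxolane should give the keto alcohol, and the carbinol configuration is irrelevant because this centre is oxidised in step 5.

**Step 3**
Reactants: 9 8-phenylmenthol; 10 2-(diethoxyphosphoryl)acetic acid
Product: 11 8-phenylmenthyl 2-(diethoxyphosphoryl)acetate
Conditions: DCC, DMAP (cat.), CH2Cl2, 0 °C → rt
Reagents that add atoms: none
Why: Steglich esterification couples hindered secondary alcohols with this acid without touching the stereocentres of the auxiliary.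

**Step 4**
Reactants: 8 8-hydroxy-6,6-dimethylundec-9-yn-2-one; 11 8-phenylmenthyl 2-(diethoxyphosphoryl)acetate
Product: 12 8-phenylmenthyl (2E)-9-hydroxy-3,7,7-trimethyldodec-2-en-10-ynoate
Conditions: NaH and 11 in excess (the carbinol travels as its alkoxide), THF, 0 °C → reflux; the minor Z isomer is removed by chromatography
Reagents that add atoms: none
Why: Horner–Wadsworth–Emmons olefination of the methyl ketone should give mainly the (E)-trisubstituted enoate, with the long chain trans to the bulky ester.

**Step 5**
Reactants: 12 8-phenylmenthyl (2E)-9-hydroxy-3,7,7-trimethyldodec-2-en-10-ynoate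
Product: 13 8-phenylmenthyl (2E)-3,7,7-trimethyl-9-oxododec-2-en-10-ynoate
Conditions: MnO2 (activated), CH2Cl2, rt
Reagents that add atoms: none
Why: MnO2 oxidation of a propargylic alcohol to the ynone is neutral, leaves the enoate untouched and merges both carbinol epimers into one compound.

**Step 6**
Reactants: 13 8-phenylmenthyl (2E)-3,7,7-trimethyl-9-oxododec-2-en-10-ynoate
Product: 15 8-phenylmenthyl (5S,10S)-6-(tert-butyldimethylsilyloxy)drima-6,8-dien-11-oate, via silyloxy-enyne 14 (not isolated)
Conditions: TBSOTf (2.2 equiv), Et3N (1.1 equiv), CH2Cl2 (0.005 M), −78 → 0 °C; then HN(SO2CF3)2 (20 mol %), 0 °C → rt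
Reagents that add atoms: tert-butyldimethylsilyl triflate, CC(C)(C)[Si](C)(C)OS(=O)(=O)C(F)(F)F
Why: Proposed new method: soft enolisation at C5, the only enolisable position of the but-2-ynoyl ketone, gives (Z)-silyloxy-enyne 14, whose C5 adds to C10 of the silylium-activated (E)-enoate (Mukaiyama–Michael), the silyl ketene acetal so formed at C9 adds to C8 of the O-silylated ynone, and the bent allenyl silyl ether is protonated at C7 by Et3NH+ and loses the acidic C9 hydrogen, so that C8=C9 appears conjugated to the ester while oxygen stays on C6 as a silyl dienol ether. The closest known reaction types are the silyl triflate/amine-mediated intramolecular double Michael reaction of enone–enoates and the acid-promoted intramolecular [4+2] cycloaddition of conjugated enynes through cyclic allenes, and neither has been shown for a ynone that acts as donor and acceptor towards a β,β-disubstituted enoate. Ring A closes in the 6-(enolexo)-exo-trig mode (C5–C10) and ring B in the 6-endo-dig mode (C9–C8). C10 is set by the auxiliary, because in the O-silylated s-trans enoate the phenyl ring stacks over one face and C5 must arrive from the open face, which gives 10S with the alcohol of the appropriate hand and the (E)-alkene. C5 is set relative to C10 by a compact, endo-like chair transition state in which C6 and C9 are both pseudo-equatorial on the nascent ring A and the ester carbonyl lies under the developing C6 oxocarbenium ion, so that H5 and the angular CH3 end up anti and the ring fusion is trans. The step needs C5→C10 and C9→C8 to win over intermolecular addition to the ynone and over γ-deprotonation of the enoate, which is secured by high dilution, by the gem-dimethyl group at C4, by the fact that every other intramolecular closure would make an eight- or ten-membered ring, and by using barely more than one equivalent of amine.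

**Step 7**
Reactants: 15 8-phenylmenthyl (5S,10S)-6-(tert-butyldimethylsilyloxy)drima-6,8-dien-11-oate
Product: 16 (5S,10S)-6-(tert-butyldimethylsilyloxy)drima-6,8-dien-11-ol
Conditions: LiAlH4, Et2O, 0 °C → reflux; Rochelle-salt work-up, Et3N-washed silica
Reagents that add atoms: none
Why: LiAlH4 reduction of the hindered conjugated ester should give the primary allylic alcohol and release the auxiliary, since the silyl dienol ether is inert to hydride and the basic work-up avoids ionisation of the acid-labile product.

**Step 8**
Reactants: 16 (5S,10S)-6-(tert-butyldimethylsilyloxy)drima-6,8-dien-11-ol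
Product: 17 (5S,10S)-6-(tert-butyldimethylsilyloxy)drima-6,8-dien-11-al
Conditions: MnO2 (activated), CH2Cl2, rt
Reagents that add atoms: none
Why: Neutral MnO2 oxidation of a primary allylic alcohol should give the push–pull dienal without acid that could strip the silyl group.

**Step 9**
Reactants: 17 (5S,10S)-6-(tert-butyldimethylsilyloxy)drima-6,8-dien-11-al
Product: 18 (5S,10S)-6-(tert-butyldimethylsilyloxy)-13,14,15,16-tetranorlabda-6,8,11-triene
Conditions: Ph3PCH3Br, KHMDS, THF, 0 °C; then 17, 0 °C → rt
Reagents that add atoms: methyltriphenylphosphonium bromide, C[P+](c1ccccc1)(c1ccccc1)c1ccccc1.[Br-]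
Why: Wittig methylenation with the small, reactive non-stabilised ylide works on hindered cyclohexene carbaldehydes of this type, adds C12, and removes the acidifying carbonyl group from C9.

**Step 10**
Reactants: 18 (5S,10S)-6-(tert-butyldimethylsilyloxy)-13,14,15,16-tetranorlabda-6,8,11-triene
Product: 20 (5S,6R,10S)-13,14,15,16-tetranorlabda-8,11-dien-6-ol, via ketone 19 (not isolated)
Conditions: TBAF, AcOH, THF, −78 → −30 °C; pH 7 buffer, cold extraction; crude 19, LiAlH4, Et2O, −78 °C
Reagents that add atoms: none
Why: Fluoride releases the extended enolate, which AcOH should protonate kinetically at the α-carbon C7 (deconjugative protonation, C8=C9 stays), and hydride should then attack the C6 ketone from the α face, opposite the axial CH3 groups on C4 and C10, to set the axial 6β (6R) alcohol.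

**Step 11**
Reactants: 20 (5S,6R,10S)-13,14,15,16-tetranorlabda-8,11-dien-6-ol
Product: 21 (5S,6R,10S)-13,14,15,16-tetranorlabda-8,11-dien-6-yl acetate
Conditions: Ac2O, DMAP, Et3N, CH2Cl2, reflux
Reagents that add atoms: acetic anhydride, CC(=O)OC(C)=O
Why: DMAP-catalysed acylation is the standard way to esterify a hindered axial secondary alcohol and proceeds with retention at C6.

**Step 12**
Reactants: 21 (5S,6R,10S)-13,14,15,16-tetranorlabda-8,11-dien-6-yl acetate; 22 4-bromofuran-2(5H)-one
Product: 24 (5S,6R,10S)-6-acetoxylabda-8,13-dien-16,15-olide, via alkylborane 23 (not isolated)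
Conditions: 9-BBN, THF, 0 °C → rt; then 22, PdCl2(dppf) (5 mol %), AsPh3, Cs2CO3, DMF–THF–H2O, rt
Reagents that add atoms: 9-borabicyclo[3.3.1]nonane, B1C2CCCC1CCC2 (retained only in 23)
Why: 9-BBN should add only to the monosubstituted C11=C12 alkene with boron at C12, leaving the tetrasubstituted alkene and the acetate untouched, and the B-alkyl Suzuki–Miyaura coupling with the β-bromobutenolide then forms C12–C13 under mild base.

**Compound list**
1 | 2-(3-chloropropyl)-2-methyl-1,3-dioxolane | CC1(CCCCl)OCCO1 | starting material
2 | 3-methylbut-2-enal | CC(C)=CC=O | starting material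
3 | [3-(2-methyl-1,3-dioxolan-2-yl)propyl]magnesium chloride | CC1(CCC[Mg]Cl)OCCO1 | intermediate
4 | {[3,3-dimethyl-6-(2-methyl-1,3-dioxolan-2-yl)hex-1-en-1-yl]oxy}trimethylsilane (E/Z mixture) | CC1(CCCC(C)(C)C=CO[Si](C)(C)C)OCCO1 | intermediate
5 | 3,3-dimethyl-6-(2-methyl-1,3-dioxolan-2-yl)hexanal | CC1(CCCC(C)(C)CC=O)OCCO1 | intermediate
6 | prop-1-yn-1-ylmagnesium bromide | CC#C[Mg]Br | starting material
7 | 6,6-dimethyl-9-(2-methyl-1,3-dioxolan-2-yl)non-2-yn-4-ol (racemic) | CC#CC(O)CC(C)(C)CCCC1(C)OCCO1 | intermediate
8 | 8-hydroxy-6,6-dimethylundec-9-yn-2-one (racemic) | CC#CC(O)CC(C)(C)CCCC(C)=O | intermediate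
9 | 5-methyl-2-(2-phenylpropan-2-yl)cyclohexan-1-ol, 8-phenylmenthol (one enantiomer; auxiliary stereochemistry not shown here or in its esters) | OC1CC(C)CCC1C(C)(C)c1ccccc1 | starting material
10 | 2-(diethoxyphosphoryl)acetic acid | CCOP(=O)(CC(=O)O)OCC | starting material
11 | 8-phenylmenthyl 2-(diethoxyphosphoryl)acetate | CCOP(=O)(CC(=O)OC1CC(C)CCC1C(C)(C)c1ccccc1)OCC | intermediate
12 | 8-phenylmenthyl (2E)-9-hydroxy-3,7,7-trimethyldodec-2-en-10-ynoate (both carbinol epimers) | CC#CC(O)CC(C)(C)CCC/C(C)=C/C(=O)OC1CC(C)CCC1C(C)(C)c1ccccc1 | intermediate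
13 | 8-phenylmenthyl (2E)-3,7,7-trimethyl-9-oxododec-2-en-10-ynoate | CC#CC(=O)CC(C)(C)CCC/C(C)=C/C(=O)OC1CC(C)CCC1C(C)(C)c1ccccc1 | intermediate
14 | 8-phenylmenthyl (2E,8Z)-9-(tert-butyldimethylsilyloxy)-3,7,7-trimethyldodeca-2,8-dien-10-ynoate | CC#C/C(O[Si](C)(C)C(C)(C)C)=C/C(C)(C)CCC/C(C)=C/C(=O)OC1CC(C)CCC1C(C)(C)c1ccccc1 | intermediate
15 | 8-phenylmenthyl (5S,10S)-6-(tert-butyldimethylsilyloxy)drima-6,8-dien-11-oate (trans-fused; ring B is a 6,8-diene with OTBS on C6, CH3 on C8 and the ester on C9) | CC(C)(C)[Si](C)(C)OC1=CC(C)=C(C(=O)OC3CC(C)CCC3C(C)(C)c3ccccc3)[C@@]2(C)CCCC(C)(C)[C@H]12 | intermediate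
16 | (5S,10S)-6-(tert-butyldimethylsilyloxy)drima-6,8-dien-11-ol | CC(C)(C)[Si](C)(C)OC1=CC(C)=C(CO)[C@@]2(C)CCCC(C)(C)[C@H]12 | intermediate
17 | (5S,10S)-6-(tert-butyldimethylsilyloxy)drima-6,8-dien-11-al | CC(C)(C)[Si](C)(C)OC1=CC(C)=C(C=O)[C@@]2(C)CCCC(C)(C)[C@H]12 | intermediate
18 | (5S,10S)-6-(tert-butyldimethylsilyloxy)-13,14,15,16-tetranorlabda-6,8,11-triene (vinyl on C9) | CC(C)(C)[Si](C)(C)OC1=CC(C)=C(C=C)[C@@]2(C)CCCC(C)(C)[C@H]12 | intermediate
19 | (5S,10S)-13,14,15,16-tetranorlabda-8,11-dien-6-one | O=C1CC(C)=C(C=C)[C@@]2(C)CCCC(C)(C)[C@H]12 | intermediate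
20 | (5S,6R,10S)-13,14,15,16-tetranorlabda-8,11-dien-6-ol (6β-OH, axial) | O[C@@H]1CC(C)=C(C=C)[C@@]2(C)CCCC(C)(C)[C@H]12 | intermediate
21 | (5S,6R,10S)-13,14,15,16-tetranorlabda-8,11-dien-6-yl acetate | CC(=O)O[C@@H]1CC(C)=C(C=C)[C@@]2(C)CCCC(C)(C)[C@H]12 | intermediate
22 | 4-bromofuran-2(5H)-one | O=C1C=C(Br)CO1 | starting material
23 | (5S,6R,10S)-12-(9-borabicyclo[3.3.1]nonan-9-yl)-13,14,15,16-tetranorlabd-8-en-6-yl acetate | CC(=O)O[C@@H]1CC(C)=C(CCB3C4CCCC3CCC4)[C@@]2(C)CCCC(C)(C)[C@H]12 | intermediate
24 | (5S,6R,10S)-6-acetoxylabda-8,13-dien-16,15-olide (CNP0128495.1) | CC(=O)O[C@@H]1CC(C)=C(CCC2=CC(=O)OC2)[C@@]2(C)CCCC(C)(C)[C@H]12 | target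

**Step count**
Total steps: 12. The longest linear sequence is 11 steps (steps 1, 2 and 4–12).

**Steps most likely to fail**

*Step 6.* The very hindered C5–C10 bond may form too slowly. In that case 14 would simply persist, or intermolecular addition to the ynone or deconjugation of the enoate would take over. Facial shielding or ring-fusion selectivity may also be poor.

The fallback uses known chemistry, replaces the polar cascade by a concerted cycloaddition, sets out from 13 and returns at 15.
- 13 would take up methanol (MeOH, DMAP cat., rt) to give the (E)-β-methoxy enone F1.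
- Kinetic α'-deprotonation and O-silylation (KHMDS, TBSCl, THF, −78 °C) would give the 1-methoxy-3-silyloxy diene F2.
- A thermal or high-pressure intramolecular Diels–Alder reaction (toluene, sealed tube, or CH2Cl2, 12 kbar) would give the cycloadduct F3.
- TBSOTf/2,6-lutidine would remove the C8 methoxy group together with the C9 hydrogen to reach 15.

*Step 10.* The proton may return at C9 or C12 instead of C7, or the ketone may be re-enolised before hydride arrives. Either event would move the double bond into conjugation and could also epimerise C5.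

The fallback sets out from 18 and returns at 20, and the free ketone never accumulates.
- Anhydrous fluoride (TBAT) in the presence of Ac2O would convert 18 into the trienyl acetate F4.
- NaBH4 in EtOH–THF–H2O at 0 °C would cleave the enol ester slowly in the presence of excess hydride.
- Each molecule of β,γ-unsaturated ketone would therefore be reduced as soon as it is released (reductive deconjugation of a dienol acetate).

*Step 12.* The bromobutenolide may decompose under base, the alkylborane may be lost by protodeboronation, or the alkylpalladium species may undergo β-hydride elimination.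

The fallback sets out from 21 and returns at 24, and it swaps the basic boron coupling for a base-free organozinc coupling.
- Hydroboration to 23 and oxidation (NaBO3, THF–H2O) would give the primary alcohol F5.
- An Appel-type iodination (I2, PPh3, imidazole) would give the iodide F6.
- Zinc insertion (Zn, LiCl, THF) would give the alkylzinc iodide F7.
- Negishi coupling with 22 (Pd(PPh3)4, THF, rt) would give 24.

**Further compounds**
F1 | step 6 | 8-phenylmenthyl (2E,10E)-11-methoxy-3,7,7-trimethyl-9-oxododeca-2,10-dienoate | CO/C(C)=C/C(=O)CC(C)(C)CCC/C(C)=C/C(=O)OC1CC(C)CCC1C(C)(C)c1ccccc1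
F2 | step 6 | 8-phenylmenthyl (2E,8Z,10E)-9-(tert-butyldimethylsilyloxy)-11-methoxy-3,7,7-trimethyldodeca-2,8,10-trienoate | CO/C(C)=C/C(O[Si](C)(C)C(C)(C)C)=C/C(C)(C)CCC/C(C)=C/C(=O)OC1CC(C)CCC1C(C)(C)c1ccccc1
F3 | step 6 | 8-phenylmenthyl (5S,10S)-6-(tert-butyldimethylsilyloxy)-8-methoxydrim-6-en-11-oate (C8 and C9 configuration inconsequential) | CC(C)(C)[Si](C)(C)OC1=CC(C)(OC)C(C(=O)OC3CC(C)CCC3C(C)(C)c3ccccc3)[C@@]2(C)CCCC(C)(C)[C@H]12
F4 | step 10 | (5S,10S)-13,14,15,16-tetranorlabda-6,8,11-trien-6-yl acetate | CC(=O)OC1=CC(C)=C(C=C)[C@@]2(C)CCCC(C)(C)[C@H]12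
F5 | step 12 | (5S,6R,10S)-12-hydroxy-13,14,15,16-tetranorlabd-8-en-6-yl acetate | CC(=O)O[C@@H]1CC(C)=C(CCO)[C@@]2(C)CCCC(C)(C)[C@H]12
F6 | step 12 | (5S,6R,10S)-12-iodo-13,14,15,16-tetranorlabd-8-en-6-yl acetate | CC(=O)O[C@@H]1CC(C)=C(CCI)[C@@]2(C)CCCC(C)(C)[C@H]12
F7 | step 12 | [(5S,6R,10S)-6-acetoxy-13,14,15,16-tetranorlabd-8-en-12-yl]zinc iodide | CC(=O)O[C@@H]1CC(C)=C(CC[Zn]I)[C@@]2(C)CCCC(C)(C)[C@H]12
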